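## Retrosynthetic overview

1. Both carbocycles are the same pentasubstituted resorcinol. In the quinone methide half (isochromene numbering) C6–OH and C8=O flank C7, which carries the CH(CH3) linker, with C5–CH3 and the C4a side chain beside them; the lactone half repeats this at C5′–C8′. That pattern is the imprint of a ketene carbon (C6), a siloxyalkyne (C7≡C8–O) and a vinyl unit (C8a, C4a, C5), which makes a benzannulation possible.
2. Last disconnections: C1 of the pyran ring (an orthoformate carbon) from bis-resorcinol 34, then the C5–C6 bond, closed by 6π electrocyclization of a dienylketene formed in situ from cyclobutenone 10 and siloxyalkyne 28.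
3. Alkyne 28 comes from lactone 22. Its benzene ring is made by the same annulation from 10 and siloxyalkyne 14, which derives from the (S)-Roche ester and supplies the linker stereocentre; its lactone carbon is added by carboxylation.
4. Cyclobutenone 10 carries the anti CH(CH3)–CH(CH3)O pair of both halves, set by a Marshall propargylation of acetaldehyde, and is made by a keteniminium–alkyne [2+2] cycloaddition.
5. Ring order: right benzene ring (step 7), right lactone (step 9), left benzene ring (step 14), left pyran as quinone methide (step 17).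

Key step: step 14

Remarks on the chemistry:
- Assumption: the Marshall propargylation proceeds with net inversion at the propargylic carbon (anti-SN2′ oxidative addition, cyclic SE2′ addition), so the (R)-mesylate gives the (3S) centre.
- Cyclobutenone 10 is used as the mixture of epimers at its ring stereocentre, which becomes sp2 in steps 7 and 14.
- Both annulations begin with the same reversible 4π ring opening of 10 to vinylketene 15. This transient has one number and one line, entered at step 7 where it first forms; it forms again from 10 under the same conditions in step 14.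
- In 29–35 the CIP label of the linker carbon changes with the substituents on the two arenes; its spatial arrangement does not, and is the one given in the SMILES (R in the target).

## Route

Step 1
Reactants: 1 (R)-but-3-yn-2-ol
Product: 2 (R)-but-3-yn-2-yl methanesulfonate
Conditions: MsCl, Et3N, CH2Cl2, −78 → 0 °C
Reagents that add atoms: methanesulfonyl chloride, CS(=O)(=O)Cl
Why: O-sulfonylation (mesylation) of the secondary alcohol does not touch the stereocentre and provides the propargylic electrophile for the next step.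

Step 2
Reactants: 2 (R)-but-3-yn-2-yl methanesulfonate; 3 acetaldehyde
Product: 5 (2R,3S)-3-methylpent-4-yn-2-ol, via allenylzinc 4 (not isolated)
Conditions: Pd(OAc)2 (5 mol%), PPh3 (5 mol%), Et2Zn (3 equiv), acetaldehyde (excess), THF, −78 → −20 °C; aq. NH4Cl
Reagents that add atoms: none
Why: Marshall propargylation, in which zerovalent palladium displaces the mesylate anti-SN2′, transmetalation with Et2Zn gives allenylzinc 4, and its SE2′ addition to acetaldehyde through a cyclic chair-like transition state should give the anti pair, the methyl-bearing centre (3S) by net inversion of the mesylate carbon and the carbinol centre (2R) by the aldehyde methyl avoiding the allenyl methyl.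

Step 3
Reactants: 5 (2R,3S)-3-methylpent-4-yn-2-ol
Product: 6 tert-butyldimethyl{[(2R,3S)-3-methylpent-4-yn-2-yl]oxy}silane
Conditions: TBSCl, imidazole, DMF, rt
Reagents that add atoms: tert-butyldimethylsilyl chloride, CC(C)(C)[Si](C)(C)Cl
Why: Standard silylation of a secondary alcohol gives a non-nucleophilic ether that should not intercept the ketenes generated later.

Step 4
Reactants: 6 tert-butyldimethyl{[(2R,3S)-3-methylpent-4-yn-2-yl]oxy}silane; 7 N,N-dimethylpropanamide
Product: 10 3-[(2S,3R)-3-(tert-butyldimethylsilyloxy)butan-2-yl]-4-methylcyclobut-2-en-1-one, via keteniminium triflate 8 (not isolated), via cyclobuteniminium triflate 9 (not isolated)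
Conditions: Tf2O, 2,4,6-collidine, ClCH2CH2Cl, −20 °C → reflux; then H2O, rt
Reagents that add atoms: water, O
Why: Ghosez keteniminium–alkyne [2+2] cycloaddition, in which the electrophilic carbon of 8 bonds to the terminal alkyne carbon, ring closure gives 9 and hydrolysis gives the 3-alkyl-4-methylcyclobutenone; the new ring stereocentre is not controlled and need not be, and the side-chain centres are not touched.

Step 5
Reactants: 11 methyl (S)-3-hydroxy-2-methylpropanoate
Product: 12 methyl (S)-3-(tert-butyldimethylsilyloxy)-2-methylpropanoate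
Conditions: TBSCl, imidazole, CH2Cl2, 0 °C → rt
Reagents that add atoms: tert-butyldimethylsilyl chloride, CC(C)(C)[Si](C)(C)Cl
Why: Standard silylation of the primary alcohol; the ester α-centre is not affected under these weakly basic conditions.

Step 6
Reactants: 12 methyl (S)-3-(tert-butyldimethylsilyloxy)-2-methylpropanoate
Product: 14 (R)-tert-butyldimethyl{[2-methyl-4-(triisopropylsilyloxy)but-3-yn-1-yl]oxy}silane, via lithium ynolate 13 (not isolated)
Conditions: CH2Br2, lithium 2,2,6,6-tetramethylpiperidide, THF, −78 °C; then 12; then n-BuLi, −78 °C → rt; then i-Pr3SiOTf, −78 → 0 °C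
Reagents that add atoms: dibromomethane, BrCBr; triisopropylsilyl trifluoromethanesulfonate, CC(C)[Si](OS(=O)(=O)C(F)(F)F)(C(C)C)C(C)C
Why: Kowalski ester homologation stopped at the ynolate, in which LiCHBr2 adds to the ester, bromine–lithium exchange on the dibromo enolate triggers a 1,2-shift of the alkyl group with retention (so the Roche stereocentre is carried over unchanged in space), and the bulky silyl triflate traps ynolate 13 on oxygen.

Step 7
Reactants: 10 3-[(2S,3R)-3-(tert-butyldimethylsilyloxy)butan-2-yl]-4-methylcyclobut-2-en-1-one; 14 (R)-tert-butyldimethyl{[2-methyl-4-(triisopropylsilyloxy)but-3-yn-1-yl]oxy}silane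
Product: 19 6-[(2R)-1-(tert-butyldimethylsilyloxy)propan-2-yl]-3-[(2S,3R)-3-(tert-butyldimethylsilyloxy)butan-2-yl]-2-methyl-5-(triisopropylsilyloxy)phenol, via vinylketene 15 (not isolated), via alkenylcyclobutenone 16 (not isolated), via dienylketene 17 (not isolated), via cyclohexadienone 18 (not isolated)
Conditions: toluene, 80 °C then 110 °C (sealed tube)
Reagents that add atoms: none
Why: Danheiser benzannulation (4π ring opening of 10, regioselective ketene–siloxyalkyne [2+2], 4π ring opening, 6π electrocyclization, tautomerization), which should place the new phenol ortho to the branched alkyne substituent and meta to the siloxy group; the stereocentres formed in 16 and 18 become sp2 and the existing ones are spectators.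

Step 8
Reactants: 19 the phenol from step 7
Product: 20 2-[(2R)-1-hydroxypropan-2-yl]-5-[(2S,3R)-3-hydroxybutan-2-yl]-4-methylbenzene-1,3-diol
Conditions: n-Bu4NF, THF, 0 °C → rt; aq. NH4Cl
Reagents that add atoms: none
Why: Fluoride-mediated desilylation removes the aryl triisopropylsilyl ether and both alkyl tert-butyldimethylsilyl ethers without affecting any stereocentre.

Step 9
Reactants: 20 the resorcinol diol from step 8
Product: 22 (3R,4S)-6,8-dihydroxy-7-[(2R)-1-hydroxypropan-2-yl]-3,4,5-trimethylisochroman-1-one, via hydroxy acid 21 (not isolated)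
Conditions: MeOMgOCO2Me (2 M in DMF), 125 °C; then 2 M HCl, THF, 0 °C → rt
Reagents that add atoms: methoxymagnesium methyl carbonate, COC(=O)O[Mg]OC
Why: Stiles carboxylation (a magnesium-chelate variant of the Kolbe–Schmitt reaction) should carboxylate the only unsubstituted ring carbon, ortho to a phenol, and on acidification acid 21 lactonizes with the neighbouring secondary alcohol by acyl–oxygen bond formation, so the carbinol centre is retained and the trans-3,4-dimethyl lactone results.

Step 10
Reactants: 22 the dihydroxy lactone from step 9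
Product: 23 (3R,4S)-6,8-bis(benzyloxy)-7-[(2R)-1-hydroxypropan-2-yl]-3,4,5-trimethylisochroman-1-one
Conditions: BnBr, K2CO3, n-Bu4NI (cat.), DMF, 50 °C
Reagents that add atoms: benzyl bromide, BrCc1ccccc1
Why: Williamson etherification under carbonate conditions alkylates the two phenols only, because the primary alcohol is not deprotonated.

Step 11
Reactants: 23 the bis(benzyl) ether alcohol from step 10
Product: 24 (2R)-2-[(3R,4S)-6,8-bis(benzyloxy)-3,4,5-trimethyl-1-oxoisochroman-7-yl]propanal
Conditions: Dess–Martin periodinane, pyridine, CH2Cl2, 0 °C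
Reagents that add atoms: none
Why: Dess–Martin oxidation under buffered, non-basic conditions gives the aldehyde without enolization of the α-aryl stereocentre; the crude aldehyde is used at once.

Step 12
Reactants: 24 the aldehyde from step 11
Product: 25 (3R,4S)-6,8-bis(benzyloxy)-7-[(2S)-but-3-yn-2-yl]-3,4,5-trimethylisochroman-1-one
Conditions: Me3SiCHN2, n-BuLi, THF, −78 °C; then 24, −78 → 0 °C
Reagents that add atoms: (trimethylsilyl)diazomethane, C[Si](C)(C)C=[N+]=[N-]
Why: Colvin rearrangement (Seyferth–Gilbert-type homologation with lithiated trimethylsilyldiazomethane) converts the aldehyde into the terminal alkyne at −78 °C, where addition should outrun enolization of the α-centre and the deactivated aryl lactone should not be attacked.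

Step 13
Reactants: 25 the terminal alkyne from step 12
Product: 28 (3R,4S)-6,8-bis(benzyloxy)-3,4,5-trimethyl-7-[(2S)-4-(triisopropylsilyloxy)but-3-yn-2-yl]isochroman-1-one, via lithium acetylide 26 (not isolated), via lithium ynolate 27 (not isolated)
Conditions: LiN(SiMe3)2, THF, −78 °C; t-BuOOLi (from t-BuOOH and LiN(SiMe3)2), −78 → 0 °C; i-Pr3SiOTf, −78 °C
Reagents that add atoms: tert-butyl hydroperoxide, CC(C)(C)OO; triisopropylsilyl trifluoromethanesulfonate, CC(C)[Si](OS(=O)(=O)C(F)(F)F)(C(C)C)C(C)C
Why: Oxidation of a lithium acetylide by lithium tert-butyl peroxide (electrophilic oxygen transfer) gives ynolate 27, which the bulky silyl triflate traps on oxygen; the amide base is chosen because it deprotonates the alkyne but does not add to the lactone.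

Step 14
Reactants: 10 3-[(2S,3R)-3-(tert-butyldimethylsilyloxy)butan-2-yl]-4-methylcyclobut-2-en-1-one; 28 the siloxyalkyne from step 13
Product: 32 (3R,4S)-6,8-bis(benzyloxy)-7-{1-[4-((2S,3R)-3-(tert-butyldimethylsilyloxy)butan-2-yl)-2-hydroxy-3-methyl-6-(triisopropylsilyloxy)phenyl]ethyl}-3,4,5-trimethylisochroman-1-one, via alkenylcyclobutenone 29 (not isolated), via dienylketene 30 (not isolated), via cyclohexadienone 31 (not isolated)
Conditions: 10 (1.3 equiv), toluene, 80 °C then 110 °C (sealed tube)
Reagents that add atoms: none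
Why: As in step 7, heating reopens 10 by 4π electrocyclic ring opening to vinylketene 15, which adds to the electron-rich siloxyalkyne 28 in a [2+2] cycloaddition to give 29; a second 4π opening gives dienylketene 30, whose 6π electrocyclization joins the ketene carbon (C6) to the methyl-bearing diene terminus (C5), and cyclohexadienone 31 tautomerizes to phenol 32. The closest known reaction type is the Danheiser benzannulation of cyclobutenones with siloxyalkynes, already used in step 7. The four-membered ring of 29 is closed by the ketene–alkyne [2+2] cycloaddition and reopened, and the six-membered carbocycle is closed by a thermally allowed disrotatory 6π electrocyclization that forms the C5–C6 bond. No new stereocentre survives, since the ring carbons of 29 and 31 become sp2, while the linker centre and the side-chain centres are spectators under neutral thermal conditions. The step needs regioselectivity in the [2+2] event, secured by the polarization of the siloxyalkyne (its nucleophilic β-carbon, the one bearing the linker, bonds to the ketene carbonyl carbon), and only the dienylketene isomer with the alkenyl terminus cis to the ketene can cyclize, the other returning reversibly to 29. In one operation the step joins the two halves, builds the left carbocycle with five of its six substituents in place, and leaves a single free ring carbon (C8a) for the last ring.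

Step 15
Reactants: 32 the coupled phenol from step 14
Product: 33 (3R,4S)-6,8-bis(benzyloxy)-7-{1-[2,6-dihydroxy-4-((2S,3R)-3-hydroxybutan-2-yl)-3-methylphenyl]ethyl}-3,4,5-trimethylisochroman-1-one
Conditions: n-Bu4NF, THF, 0 °C → rt; aq. NH4Cl
Reagents that add atoms: none
Why: Fluoride-mediated desilylation removes the aryl triisopropylsilyl and the alkyl tert-butyldimethylsilyl ether; the lactone and benzyl ethers should be stable.

Step 16
Reactants: 33 the bis(benzyl) ether from step 15
Product: 34 (3R,4S)-7-{1-[2,6-dihydroxy-4-((2S,3R)-3-hydroxybutan-2-yl)-3-methylphenyl]ethyl}-6,8-dihydroxy-3,4,5-trimethylisochroman-1-one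
Conditions: H2 (1 atm), Pd/C, EtOAc–MeOH, rt
Reagents that add atoms: none
Why: Catalytic hydrogenolysis cleaves the two benzyl ethers; nothing else in the molecule is reducible under these conditions, and the diaryl-methine linker is not an activated C–O or C–N bond.

Step 17
Reactants: 34 the bis-resorcinol from step 16
Product: 36 Dicitrtinone H, via cyclic ethyl acetal 35 (not isolated)
Conditions: HC(OEt)3, CF3CO2H, CH2Cl2, 0 °C → rt
Reagents that add atoms: triethyl orthoformate, CCOC(OCC)OCC
Why: Acid-promoted formylation with the orthoformate at the only unsubstituted ring carbon (ortho to one phenol and para to the other), acetalization by the side-chain alcohol to 35 and loss of ethanol give an isochromenylium ion whose deprotonation at the 8-oxygen gives the quinone methide (citrinin-type closure), with no stereocentre touched.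

## Compound list

1 | (R)-but-3-yn-2-ol | C[C@@H](O)C#C | starting material
2 | (R)-but-3-yn-2-yl methanesulfonate | C[C@@H](OS(C)(=O)=O)C#C | intermediate
3 | acetaldehyde | CC=O | starting material
4 | (aS)-buta-1,2-dien-1-yl(ethyl)zinc (allenylzinc) | CC[Zn]C([H])=[C@@]=C([H])C | intermediate
5 | (2R,3S)-3-methylpent-4-yn-2-ol (anti) | C#C[C@H](C)[C@@H](C)O | intermediate
6 | tert-butyldimethyl{[(2R,3S)-3-methylpent-4-yn-2-yl]oxy}silane | C#C[C@H](C)[C@@H](C)O[Si](C)(C)C(C)(C)C | intermediate
7 | N,N-dimethylpropanamide | CCC(=O)N(C)C | starting material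
8 | N,N-dimethyl-N-(prop-1-en-1-ylidene)ammonium trifluoromethanesulfonate (keteniminium triflate) | CC=C=[N+](C)C.[O-]S(=O)(=O)C(F)(F)F | intermediate
9 | N-{3-[(2S,3R)-3-(tert-butyldimethylsilyloxy)butan-2-yl]-4-methylcyclobut-2-en-1-ylidene}-N-methylmethanaminium trifluoromethanesulfonate (cyclobuteniminium triflate, both ring epimers) | C[N+](C)=C1C=C([C@H](C)[C@@H](C)O[Si](C)(C)C(C)(C)C)C1C.[O-]S(=O)(=O)C(F)(F)F | intermediate
10 | 3-[(2S,3R)-3-(tert-butyldimethylsilyloxy)butan-2-yl]-4-methylcyclobut-2-en-1-one (both epimers at C4) | O=C1C=C([C@H](C)[C@@H](C)O[Si](C)(C)C(C)(C)C)C1C | intermediate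
11 | methyl (S)-3-hydroxy-2-methylpropanoate (Roche ester) | COC(=O)[C@@H](C)CO | starting material
12 | methyl (S)-3-(tert-butyldimethylsilyloxy)-2-methylpropanoate | COC(=O)[C@@H](C)CO[Si](C)(C)C(C)(C)C | intermediate
13 | lithium (R)-4-(tert-butyldimethylsilyloxy)-3-methylbut-1-yn-1-olate (ynolate) | [Li]OC#C[C@@H](C)CO[Si](C)(C)C(C)(C)C | intermediate
14 | (R)-tert-butyldimethyl{[2-methyl-4-(triisopropylsilyloxy)but-3-yn-1-yl]oxy}silane | CC(C)[Si](OC#C[C@@H](C)CO[Si](C)(C)C(C)(C)C)(C(C)C)C(C)C | intermediate
15 | (E)-3-[(2S,3R)-3-(tert-butyldimethylsilyloxy)butan-2-yl]penta-1,3-dien-1-one (vinylketene) | O=C=C/C(=C/C)[C@H](C)[C@@H](C)O[Si](C)(C)C(C)(C)C | intermediate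
16 | 2-[(2R)-1-(tert-butyldimethylsilyloxy)propan-2-yl]-4-[(2E,4S,5R)-5-(tert-butyldimethylsilyloxy)-4-methylhex-2-en-3-yl]-3-(triisopropylsilyloxy)cyclobut-2-en-1-one (both epimers at C4) | O=C1C([C@@H](C)CO[Si](C)(C)C(C)(C)C)=C(O[Si](C(C)C)(C(C)C)C(C)C)C1/C(=C/C)[C@H](C)[C@@H](C)O[Si](C)(C)C(C)(C)C | intermediate
17 | (3E,5E)-2-[(2R)-1-(tert-butyldimethylsilyloxy)propan-2-yl]-5-[(2S,3R)-3-(tert-butyldimethylsilyloxy)butan-2-yl]-3-(triisopropylsilyloxy)hepta-1,3,5-trien-1-one (dienylketene) | O=C=C([C@@H](C)CO[Si](C)(C)C(C)(C)C)/C(O[Si](C(C)C)(C(C)C)C(C)C)=C\C(=C\C)[C@H](C)[C@@H](C)O[Si](C)(C)C(C)(C)C | intermediate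
18 | 2-[(2R)-1-(tert-butyldimethylsilyloxy)propan-2-yl]-5-[(2S,3R)-3-(tert-butyldimethylsilyloxy)butan-2-yl]-6-methyl-3-(triisopropylsilyloxy)cyclohexa-2,4-dien-1-one (both epimers at C6) | O=C1C([C@@H](C)CO[Si](C)(C)C(C)(C)C)=C(O[Si](C(C)C)(C(C)C)C(C)C)C=C([C@H](C)[C@@H](C)O[Si](C)(C)C(C)(C)C)C1C | intermediate
19 | 6-[(2R)-1-(tert-butyldimethylsilyloxy)propan-2-yl]-3-[(2S,3R)-3-(tert-butyldimethylsilyloxy)butan-2-yl]-2-methyl-5-(triisopropylsilyloxy)phenol | Cc1c(O)c([C@@H](C)CO[Si](C)(C)C(C)(C)C)c(O[Si](C(C)C)(C(C)C)C(C)C)cc1[C@H](C)[C@@H](C)O[Si](C)(C)C(C)(C)C | intermediate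
20 | 2-[(2R)-1-hydroxypropan-2-yl]-5-[(2S,3R)-3-hydroxybutan-2-yl]-4-methylbenzene-1,3-diol | Cc1c(O)c([C@@H](C)CO)c(O)cc1[C@H](C)[C@@H](C)O | intermediate
21 | 2,4-dihydroxy-6-[(2S,3R)-3-hydroxybutan-2-yl]-3-[(2R)-1-hydroxypropan-2-yl]-5-methylbenzoic acid | Cc1c(O)c([C@@H](C)CO)c(O)c(C(=O)O)c1[C@H](C)[C@@H](C)O | intermediate
22 | (3R,4S)-6,8-dihydroxy-7-[(2R)-1-hydroxypropan-2-yl]-3,4,5-trimethylisochroman-1-one | Cc1c(O)c([C@@H](C)CO)c(O)c2c1[C@H](C)[C@@H](C)OC2=O | intermediate
23 | (3R,4S)-6,8-bis(benzyloxy)-7-[(2R)-1-hydroxypropan-2-yl]-3,4,5-trimethylisochroman-1-one | Cc1c(OCc3ccccc3)c([C@@H](C)CO)c(OCc3ccccc3)c2c1[C@H](C)[C@@H](C)OC2=O | intermediate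
24 | (2R)-2-[(3R,4S)-6,8-bis(benzyloxy)-3,4,5-trimethyl-1-oxoisochroman-7-yl]propanal | Cc1c(OCc3ccccc3)c([C@@H](C)C=O)c(OCc3ccccc3)c2c1[C@H](C)[C@@H](C)OC2=O | intermediate
25 | (3R,4S)-6,8-bis(benzyloxy)-7-[(2S)-but-3-yn-2-yl]-3,4,5-trimethylisochroman-1-one | Cc1c(OCc3ccccc3)c([C@@H](C)C#C)c(OCc3ccccc3)c2c1[C@H](C)[C@@H](C)OC2=O | intermediate
26 | lithium acetylide of 25 | Cc1c(OCc3ccccc3)c([C@@H](C)C#C[Li])c(OCc3ccccc3)c2c1[C@H](C)[C@@H](C)OC2=O | intermediate
27 | lithium ynolate from 26, lithium (3S)-3-[(3R,4S)-6,8-bis(benzyloxy)-3,4,5-trimethyl-1-oxoisochroman-7-yl]but-1-yn-1-olate | Cc1c(OCc3ccccc3)c([C@@H](C)C#CO[Li])c(OCc3ccccc3)c2c1[C@H](C)[C@@H](C)OC2=O | intermediate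
28 | (3R,4S)-6,8-bis(benzyloxy)-3,4,5-trimethyl-7-[(2S)-4-(triisopropylsilyloxy)but-3-yn-2-yl]isochroman-1-one | Cc1c(OCc3ccccc3)c([C@@H](C)C#CO[Si](C(C)C)(C(C)C)C(C)C)c(OCc3ccccc3)c2c1[C@H](C)[C@@H](C)OC2=O | intermediate
29 | 2-{1-[(3R,4S)-6,8-bis(benzyloxy)-3,4,5-trimethyl-1-oxoisochroman-7-yl]ethyl}-4-[(2E,4S,5R)-5-(tert-butyldimethylsilyloxy)-4-methylhex-2-en-3-yl]-3-(triisopropylsilyloxy)cyclobut-2-en-1-one (both epimers at C4; linker as in 28) | O=C1C([C@H](C)c2c(OCc4ccccc4)c(C)c3c(c2OCc4ccccc4)C(=O)O[C@H](C)[C@H]3C)=C(O[Si](C(C)C)(C(C)C)C(C)C)C1/C(=C/C)[C@H](C)[C@@H](C)O[Si](C)(C)C(C)(C)C | intermediate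
30 | (3E,5E)-2-{1-[(3R,4S)-6,8-bis(benzyloxy)-3,4,5-trimethyl-1-oxoisochroman-7-yl]ethyl}-5-[(2S,3R)-3-(tert-butyldimethylsilyloxy)butan-2-yl]-3-(triisopropylsilyloxy)hepta-1,3,5-trien-1-one (dienylketene; linker as in 28) | O=C=C([C@H](C)c2c(OCc4ccccc4)c(C)c3c(c2OCc4ccccc4)C(=O)O[C@H](C)[C@H]3C)/C(O[Si](C(C)C)(C(C)C)C(C)C)=C\C(=C\C)[C@H](C)[C@@H](C)O[Si](C)(C)C(C)(C)C | intermediate
31 | 2-{1-[(3R,4S)-6,8-bis(benzyloxy)-3,4,5-trimethyl-1-oxoisochroman-7-yl]ethyl}-5-[(2S,3R)-3-(tert-butyldimethylsilyloxy)butan-2-yl]-6-methyl-3-(triisopropylsilyloxy)cyclohexa-2,4-dien-1-one (both epimers at C6; linker as in 28) | O=C1C([C@H](C)c2c(OCc4ccccc4)c(C)c3c(c2OCc4ccccc4)C(=O)O[C@H](C)[C@H]3C)=C(O[Si](C(C)C)(C(C)C)C(C)C)C=C([C@H](C)[C@@H](C)O[Si](C)(C)C(C)(C)C)C1C | intermediate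
32 | (3R,4S)-6,8-bis(benzyloxy)-7-{1-[4-((2S,3R)-3-(tert-butyldimethylsilyloxy)butan-2-yl)-2-hydroxy-3-methyl-6-(triisopropylsilyloxy)phenyl]ethyl}-3,4,5-trimethylisochroman-1-one (linker as in the SMILES) | Cc1c(O)c([C@H](C)c2c(OCc4ccccc4)c(C)c3c(c2OCc4ccccc4)C(=O)O[C@H](C)[C@H]3C)c(O[Si](C(C)C)(C(C)C)C(C)C)cc1[C@H](C)[C@@H](C)O[Si](C)(C)C(C)(C)C | intermediate
33 | (3R,4S)-6,8-bis(benzyloxy)-7-{1-[2,6-dihydroxy-4-((2S,3R)-3-hydroxybutan-2-yl)-3-methylphenyl]ethyl}-3,4,5-trimethylisochroman-1-one (linker as in the SMILES) | Cc1c(O)c([C@H](C)c2c(OCc4ccccc4)c(C)c3c(c2OCc4ccccc4)C(=O)O[C@H](C)[C@H]3C)c(O)cc1[C@H](C)[C@@H](C)O | intermediate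
34 | (3R,4S)-7-{1-[2,6-dihydroxy-4-((2S,3R)-3-hydroxybutan-2-yl)-3-methylphenyl]ethyl}-6,8-dihydroxy-3,4,5-trimethylisochroman-1-one (linker as in the SMILES) | Cc1c(O)c([C@H](C)c2c(O)c(C)c3c(c2O)C(=O)O[C@H](C)[C@H]3C)c(O)cc1[C@H](C)[C@@H](C)O | intermediate
35 | (3R,4S)-7-{1-[(3R,4S)-1-ethoxy-6,8-dihydroxy-3,4,5-trimethylisochroman-7-yl]ethyl}-6,8-dihydroxy-3,4,5-trimethylisochroman-1-one (both epimers at the acetal carbon; linker as in the SMILES) | CCOC1O[C@H](C)[C@@H](C)c2c(C)c(O)c([C@H](C)c3c(O)c(C)c4c(c3O)C(=O)O[C@H](C)[C@H]4C)c(O)c12 | intermediate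
36 | Dicitrtinone H, (3R,4S)-6,8-dihydroxy-7-{(1R)-1-[(3R,4S)-6-hydroxy-3,4,5-trimethyl-8-oxo-4,8-dihydro-3H-isochromen-7-yl]ethyl}-3,4,5-trimethylisochroman-1-one | CC1=C2C(=CO[C@H](C)[C@H]2C)C(=O)C([C@H](C)c2c(O)c(C)c3c(c2O)C(=O)O[C@H](C)[C@H]3C)=C1O | target

## Step count and risks

Total step count: 17. Longest linear sequence: 15 (steps 1–4, then 7–17); the branch through steps 5–6 joins at step 7.

Steps most likely to fail:

1. Step 9. Carboxylation at the ring carbon next to the branched side chain may be slow or reversible, and the 2,4-dihydroxybenzoic acid may lose CO2 before it lactonizes. The fallback sets out from 20: benzylation of both phenols (BnBr, K2CO3, DMF) should give the bis(benzyl) ether diol F1; N-bromosuccinimide in MeCN at 0 °C should brominate the single free ring position to the aryl bromide F2; palladium-catalysed carbonylative lactonization (Pd(OAc)2, Xantphos, CO 1 atm, Et3N, toluene, 100 °C) should then close the six-membered lactone through the secondary alcohol (the primary alcohol could only close a seven-membered ring). The fallback comes back to the route at 23.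

2. Step 13. The acetylide or the peroxide anion may add to the lactone carbonyl, and the ynolate may be silylated on carbon to a silylketene. The fallback sets out from 25 and reverses the polarity of the alkyne: hydroxy(tosyloxy)iodobenzene in CH2Cl2 should give the alkynyl(phenyl)iodonium tosylate F3; catalytic CuOTf in MeCN should collapse it, with loss of iodobenzene, to the alkynyl tosylate F4; MeLi in THF at −78 °C should attack sulfur and release ynolate 27, which is silylated with i-Pr3SiOTf. The fallback comes back to the route at 28.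

3. Step 17. Acid may protonate the electron-rich ring at the carbon bearing the linker and cause retro-Friedel–Crafts cleavage or epimerization at the doubly benzylic centre, and the quinone methide may hydrate or oligomerize. The fallback sets out from 34 and formylates under basic conditions: magnesium-mediated ortho-formylation (MgCl2, Et3N, paraformaldehyde, MeCN, reflux; Casnati–Skattebøl conditions) should give the salicylaldehyde F5, in equilibrium with its lactol, at the only free ortho position; brief treatment with AcOH and molecular sieves in CH2Cl2 should then effect dehydrative closure. The fallback comes back to the route at 36.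

Further compounds
F1 | step 9 | (2R,3S)-3-{3,5-bis(benzyloxy)-4-[(2R)-1-hydroxypropan-2-yl]-2-methylphenyl}butan-2-ol | Cc1c(OCc2ccccc2)c([C@@H](C)CO)c(OCc2ccccc2)cc1[C@H](C)[C@@H](C)O
F2 | step 9 | (2R,3S)-3-{3,5-bis(benzyloxy)-6-bromo-4-[(2R)-1-hydroxypropan-2-yl]-2-methylphenyl}butan-2-ol | Cc1c(OCc2ccccc2)c([C@@H](C)CO)c(OCc2ccccc2)c(Br)c1[C@H](C)[C@@H](C)O
F3 | step 13 | alkynyl(phenyl)iodonium tosylate derived from 25 (stereocentres unchanged in space) | Cc1c(OCc3ccccc3)c([C@@H](C)C#C[I+]c3ccccc3)c(OCc3ccccc3)c2c1[C@H](C)[C@@H](C)OC2=O.Cc1ccc(S(=O)(=O)[O-])cc1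
F4 | step 13 | alkynyl 4-methylbenzenesulfonate derived from 25, (3S)-3-[(3R,4S)-6,8-bis(benzyloxy)-3,4,5-trimethyl-1-oxoisochroman-7-yl]but-1-yn-1-yl tosylate | Cc1c(OCc3ccccc3)c([C@@H](C)C#COS(=O)(=O)c3ccc(C)cc3)c(OCc3ccccc3)c2c1[C@H](C)[C@@H](C)OC2=O
F5 | step 17 | 3-{1-[(3R,4S)-6,8-dihydroxy-3,4,5-trimethyl-1-oxoisochroman-7-yl]ethyl}-2,4-dihydroxy-6-[(2S,3R)-3-hydroxybutan-2-yl]-5-methylbenzaldehyde (linker as in 34) | O=Cc1c(O)c([C@H](C)c2c(O)c(C)c3c(c2O)C(=O)O[C@H](C)[C@H]3C)c(O)c(C)c1[C@H](C)[C@@H](C)O
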